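The earlier runs and the new flask are calculated with made-up constants; the scatter is artificial.

Late in the winter run Ux is still climbing at its early pace: 5.9% at 30.0 min, 19.8% at 90.0 min. The summer run, with more Wu, ends at 19.6%, so these two Wu charges read alike. The dusk run, with more Yx and less Wu, ends at 24.8%; if its smaller Wu charge costs nothing, this reads as Yx to the power 0.568, near a square root. One reading of that order is a small amount of free Aj, released from Yx and used by Ul. On that reading, which these runs do not test, free Aj goes as the root of Yx over Ul, and the rate as the root of Ul times Yx.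

| flask | Ul | Yx | Wu | remark | time |
|---|---|---|---|---|---|
| winter | 20 mM | 22 mM | 56 mM | run made earlier |  |
| summer | 20 mM | 22 mM | 88 mM | run made earlier |  |
| dusk | 20 mM | 33 mM | 40 mM | run made earlier |  |
| flask | 20 mM | 22.0 mM | 40.0 mM |  | 1.5 h |

| run | time / min | Ul / % | Ux / % |
|---|---|---|---|
| winter | 12.0 | 98.3 | 2.5 |
| winter | 30.0 | 93.8 | 5.9 |
| winter | 60.0 | 86.1 | 13.4 |
| winter | 90.0 | 81.1 | 19.8 |
| summer | 12.0 | 97.4 | 1.7 |
| summer | 30.0 | 92.9 | 6.2 |
| summer | 60.0 | 86.9 | 12.6 |
| summer | 90.0 | 79.9 | 19.6 |
| dusk | 8.00 | 98.0 | 1.5 |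
| dusk | 15.0 | 95.9 | 3.3 |
| dusk | 40.0 | 89.3 | 10.7 |
| dusk | 90.0 | 75.7 | 24.8 |

(scatter of a reading: 0.5 percentage points)

- solid, in amounts per volume of the solution: Wu
- the numbers in the tables scatter with a standard deviation of 0.5 percentage points
- at the start none of Wu is in solution
- the earlier runs do not show how much of Aj is bound; that part of a forecast is a guess

- part of the Ul that has reacted at 1.5 h
- share of the unused Aj that is free and not bound as Yx, at 1.5 h

From the mean end Ux of winter and summer, 19.7%, one dimensionless number follows, for this flask 19.7%: the reach, the part of Ul reacted, scaled from winter by the root of Yx over Ul and by the time. Is one number enough? The dusk run has this flask's Wu but also more Yx, so it cannot part the two effects, and every run charged the same Ul, so the root of Ul stands untested. The runs do not show how much of Aj is bound, so the reach gives no free share.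

The forecast gave 19% and 20%, reading that “free Aj is the active species”.

The flask gives 20.1% reacted against a reach of 19.7%, with 5.53% of the unused Aj free and the remainder bound as Yx, its resting state.

    Ul + Aj → Gy + Ux (k = 0.0438 M⁻¹ s⁻¹)
    Aj + Gy ⇌ Yx, settled at all times (K = 1.60 × 10⁵ M⁻¹)
    Gy + Wy ⇌ Lx (K = 4.86 × 10⁶ M⁻¹, k = 0.167 M⁻¹ s⁻¹)
    Wu ⇌ Wy, rate k4*(cs4 - [Wy]) while solid is left; crystals form when [Wy] > cs4 (solubility = 8.10 mM, k = 8.84 × 10⁻⁴ s⁻¹)
    Gy → Wa (k = 0.0118 s⁻¹)

The neighbouring flask, with 50 mM of Ul and its other charges unchanged, has a reach of 12.5%. At 1.50 h its free Aj stands at 0.567 mM against 0.995 mM in the flask, and its Ul has reacted to 13.0%.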